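Ring C (eleven-membered) is cut at C8–C9 (Suzuki–Miyaura ring closure) and at C1–C14 (acylation of a C1 vinyllithium); trinervitane numbers, listed below, are used. Ring A (C1, C2, C3, C4, C16, C15) is not built as a cyclohexene: a Pauson–Khand reaction gives a cis-bicyclo[3.3.0]octanone in which C2 is bonded directly to C15, and the key step inserts C1 as dibromocarbene between these atoms through the silyl enol ether. One operation thus enlarges the five-membered ring, creates the tetrasubstituted C1=C15 alkene beside the C2 oxygen and leaves bromine on C1 as the handle for C14. It exploits the 2-oxy-1-alkyl-15-methylcyclohex-1(15)-ene array of ring A.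

Key step: step 8

Remark on numbering: ring A = C1, C2, C3, C4, C16, C15 (C1=C15, oxygen on C2 and C3, Me-18 on C4, Me-17 on C15); ring B = C4, C5, C6, C7, C16; ring C = C1, C15, C16, C7, C8 (=C19H2), C9=C10, C11, C12 (Me-20), C13, C14 (OAc). "Up" is the face of rings A/B that carries Me-18 and H-16 (the convex face); "down" is the opposite face.

Assumption: in step 4 the C7 ether should end up cis to Me-18; because C7 becomes a ketone in step 12, the opposite outcome would be corrected by using the (R,R)-catalyst in step 2.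

Step 1
Reactants: 1 ethyl 4-methylpent-4-enoate
Product: 3 7-methyloct-7-en-2-yn-4-one, via Weinreb amide 2 (not isolated)
Conditions: MeNHOMe·HCl, iPrMgCl, THF, −20 °C; then CH3C≡CMgBr, −20 to 0 °C; inverse quench into cold 1 M HCl
Reagents that add atoms: 1-propynylmagnesium bromide, CC#C[Mg]Br
Why: One-pot Weinreb ketone synthesis: the magnesium amide converts the ester into the N-methoxy-N-methyl amide, whose chelated adduct with the alkynyl Grignard reagent stops at the ketone stage, and the acidic inverse quench keeps the liberated amine from adding to the ynone.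

Step 2
Reactants: 3 7-methyloct-7-en-2-yn-4-one
Product: 4 (S)-7-methyloct-7-en-2-yn-4-ol
Conditions: RuCl[(S,S)-TsDPEN](p-cymene) (1 mol %), iPrOH, 25 °C
Reagents that add atoms: none
Why: Noyori asymmetric transfer hydrogenation of an alkynyl ketone; the (S,S)-catalyst distinguishes the alkynyl from the alkyl group and should give the (S)-alcohol, which installs C7 as a temporary control element.

Step 3
Reactants: 4 (S)-7-methyloct-7-en-2-yn-4-ol
Product: 5 (S)-4-[(4-methoxybenzyl)oxy]-7-methyloct-7-en-2-yne
Conditions: NaH, 4-methoxybenzyl chloride, Bu4NI (cat.), THF/DMF, 0 to 25 °C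
Reagents that add atoms: 4-methoxybenzyl chloride, COc1ccc(CCl)cc1
Why: Williamson etherification; the 4-methoxybenzyl ether withstands the later bases and is removable oxidatively in step 11 without touching silyl ethers.

Step 4
Reactants: 5 (S)-4-[(4-methoxybenzyl)oxy]-7-methyloct-7-en-2-yne
Product: 6 bicyclic enone (4-[(4-methoxybenzyl)oxy]-3,6a-dimethyl-4,5,6,6a-tetrahydropentalen-2(1H)-one, ether cis to the angular methyl)
Conditions: Co2(CO)8 (10 mol %), tetramethylthiourea (60 mol %), CO (1 atm), toluene, 70 °C
Reagents that add atoms: carbon monoxide, [C-]#[O+]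
Why: Pauson–Khand (2+2+1) cycloaddition closes ring B and the five-membered precursor of ring A and creates the quaternary C4; the C7 ether avoids the alkyne methyl group in the metallacycle-forming step and should end up on the face of the new angular methyl, so that C7 controls C4, and the minor C4 epimer is removed by chromatography at this stage.

Step 5
Reactants: 6 bicyclic enone
Product: 7 cis-fused bicyclic ketone (H-16 up; C15 epimers)
Conditions: Mn(dpm)3 (5 mol %; dpm = 2,2,6,6-tetramethylheptane-3,5-dionate), PhSiH3, iPrOH, 25 °C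
Reagents that add atoms: none
Why: Hydrogen-atom-transfer conjugate reduction of the tetrasubstituted enone (the manganese hydride gives H to C16 and leaves the stabilised C15 radical); only the cis fusion of a bicyclo[3.3.0]octane is accessible, so H-16 should come out cis to Me-18, and C15 is of no concern because it becomes trigonal again in step 7.

Step 6
Reactants: 7 cis-fused bicyclic ketone
Product: 8 3-hydroxy ketone (3-OH up)
Conditions: LiN(iPr)2 (1.1 equiv), THF, −78 °C; then 2-(phenylsulfonyl)-3-phenyloxaziridine, −78 °C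
Reagents that add atoms: 2-(phenylsulfonyl)-3-phenyloxaziridine, O=S(=O)(c1ccccc1)N1OC1c1ccccc1
Why: Kinetic deprotonation should occur at the less substituted C3 methylene, and Davis oxidation of the enolate from the convex face of the cis-fused bicycle places the 3-hydroxy group cis to Me-18 and H-16.

Step 7
Reactants: 8 3-hydroxy ketone
Product: 9 bis(trimethylsilyl) compound (C2=C15 silyl enol ether, 3-OSiMe3)
Conditions: LiN(iPr)2 (2.3 equiv), THF, −78 to −40 °C; then Me3SiCl, −78 to 0 °C
Reagents that add atoms: chlorotrimethylsilane, C[Si](C)(C)Cl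
Why: Double deprotonation and O-silylation; C3 already carries an oxygen anion and is not deprotonated, so the silyl enol ether should form only towards C15, and the labile silyl ether masks O-3 for one step.

Step 8
Reactants: 9 bis(trimethylsilyl) compound
Product: 12 bromo-enone ketol (1-bromo-3-hydroxy-2-oxo ring A), via dibromocyclopropane 10 (not isolated), via silyl ether 11 (not isolated)
Conditions: CHBr3, KOtBu (added slowly), pentane, −30 to 25 °C; then 1 M HCl, THF, 0 °C
Reagents that add atoms: bromoform, BrC(Br)Br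
Why: KOtBu and CHBr3 generate dibromocarbene by α-elimination, which adds in a concerted (2+1) step to the electron-rich C2=C15 silyl enol ether of the five-membered ring (C2, C3, C4, C16, C15) to give the 1-siloxy-6,6-dibromobicyclo[3.1.0]hexane unit of 10; siloxy-assisted loss of the endo bromide then drives a disrotatory two-electron electrocyclic opening that breaks the old C2–C15 bond, so that the carbene carbon becomes C1 of a six-membered ring, and loss of the silyl group from the O-silyl oxocarbenium ion gives the 2-bromo-enone. The closest known reaction type is the dihalocarbene ring enlargement of cyclic silyl enol ethers to 2-halocycloalk-2-enones, a case of the gem-dihalocyclopropane to allyl cation rearrangement. The only ring closed is the transient cyclopropane, formed by cheletropic addition of the carbene to one face of the alkene, and ring A arises from it by cleavage of the shared bond, not by a cyclisation. No lasting stereocentre is created, because C2 and C15 become trigonal again and both faces of attack converge on one product, while C3, C4, C7 and C16 are not touched. The step needs regioselectivity (C1 between C2 and C15, not between C2 and C3) and chemoselectivity for the enol ether over the anisyl ring; the first is secured by the position of the enol ether fixed in step 7, the second by the high nucleophilicity of the tetrasubstituted enol ether. The acidic work-up should complete the ring opening and remove the trimethylsilyl group from O-3.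

Step 9
Reactants: 12 bromo-enone ketol
Product: 13 trans-2,3-diol (2-OH down, 3-OH up)
Conditions: Me4NBH(OAc)3, MeCN/AcOH (1:1), −30 °C
Reagents that add atoms: none
Why: Hydroxyl-directed triacetoxyborohydride reduction (Evans–Saksena type): boron is bound by the 3-hydroxy group and hydride is delivered intramolecularly to the same face of the C2 carbonyl, which should give the trans-diol, and the reagent does not reduce the enone without this delivery.

Step 10
Reactants: 13 trans-2,3-diol
Product: 15 2-O-TBS 3-O-TES bis-silyl ether, via mono-silyl ether 14 (not isolated)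
Conditions: TBSOTf (1.05 equiv), 2,6-lutidine, CH2Cl2, −78 °C; then TESOTf, −78 to 0 °C
Reagents that add atoms: tert-butyldimethylsilyl triflate, CC(C)(C)[Si](C)(C)OS(=O)(=O)C(F)(F)F; triethylsilyl triflate, CC[Si](CC)(CC)OS(=O)(=O)C(F)(F)F
Why: Silylation; the allylic 2-hydroxy group is far less hindered than the 3-hydroxy group next to the quaternary C4 and should react first at low temperature, after which the triethylsilyl triflate caps O-3, so that the two oxygens are differentiated in one flask.

Step 11
Reactants: 15 bis-silyl ether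
Product: 16 C7 alcohol
Conditions: DDQ, CH2Cl2/pH 7 buffer (10:1), 0 to 25 °C
Reagents that add atoms: none
Why: Oxidative cleavage of the 4-methoxybenzyl ether by single-electron oxidation of the electron-rich arene; silyl ethers and the electron-poor bromoalkene are inert.

Step 12
Reactants: 16 C7 alcohol
Product: 17 C7 ketone
Conditions: Dess–Martin periodinane, NaHCO3, CH2Cl2, 25 °C
Reagents that add atoms: none
Why: Dess–Martin oxidation under buffered conditions; C7 has served as control element and becomes trigonal.

Step 13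
Reactants: 17 C7 ketone
Product: 18 methyl enol ether (C7=C8(OMe)CH3)
Conditions: [Ph3PCH(OMe)CH3]Cl, KN(SiMe3)2, THF, −78 to 0 °C
Reagents that add atoms: (1-methoxyethyl)triphenylphosphonium chloride, COC(C)[P+](c1ccccc1)(c1ccccc1)c1ccccc1.[Cl-]
Why: Wittig olefination with the α-methoxy ylide turns the ketone into a methyl enol ether, a masked acetyl group (C8 and C19) that tolerates the organolithium chemistry of step 17; the alkene geometry is of no consequence.

Step 14
Reactants: 19 (S)-4-benzyloxazolidin-2-one; 20 (E)-but-2-enoyl chloride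
Product: 21 (S)-4-benzyl-3-[(E)-but-2-enoyl]oxazolidin-2-one
Conditions: n-BuLi, THF, −78 °C; then 20, −78 to 0 °C
Reagents that add atoms: none
Why: N-Acylation of the lithiated oxazolidinone with the acid chloride.

Step 15
Reactants: 21 (S)-4-benzyl-3-[(E)-but-2-enoyl]oxazolidin-2-one
Product: 22 (S)-4-benzyl-3-[(S)-3-methylhex-5-enoyl]oxazolidin-2-one
Conditions: allyltrimethylsilane, TiCl4, CH2Cl2, −78 °C
Reagents that add atoms: allyltrimethylsilane, C=CC[Si](C)(C)C
Why: Hosomi–Sakurai conjugate allylation; TiCl4 chelates both imide carbonyl groups in the s-cis conformation and the allylsilane attacks the β-carbon from the face opposite to the benzyl group, which should give the (S)-configuration of the later C12.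

Step 16
Reactants: 22 (S)-4-benzyl-3-[(S)-3-methylhex-5-enoyl]oxazolidin-2-one
Product: 23 (S)-N-methoxy-N,3-dimethylhex-5-enamide
Conditions: MeNHOMe·HCl, AlMe3, CH2Cl2, 0 to 25 °C
Reagents that add atoms: N,O-dimethylhydroxylamine hydrochloride, CNOC.Cl
Why: Aluminium amide transamination of the unhindered exocyclic imide carbonyl gives the Weinreb amide and returns the auxiliary.

Step 17
Reactants: 18 methyl enol ether; 23 (S)-N-methoxy-N,3-dimethylhex-5-enamide
Product: 25 C14 enone, via vinyllithium 24 (not isolated)
Conditions: t-BuLi (2.1 equiv), THF, −78 °C; then 23, −78 to −30 °C; aqueous NH4Cl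
Reagents that add atoms: none
Why: Bromine–lithium exchange gives the C1 vinyllithium, which acylates the Weinreb amide and forms the C1–C14 bond; the chelated adduct prevents over-addition, and the enol ether, silyl ethers and terminal alkene are inert.

Step 18
Reactants: 25 C14 enone
Product: 26 (14S)-allylic alcohol
Conditions: (R)-2-methyl-CBS-oxazaborolidine, catecholborane, toluene, −78 °C
Reagents that add atoms: none
Why: Corey–Bakshi–Shibata reduction under reagent control: the tetrasubstituted alkenyl group acts as the large and the C13 methylene as the small substituent, so the (R)-oxazaborolidine should give the (14S)-alcohol, and catecholborane does not hydroborate the alkenes at this temperature.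

Step 19
Reactants: 26 (14S)-allylic alcohol
Product: 27 methyl ketone diol (7-acetyl down, H-7 up; 3-OH and 14-OH free; 2-OTBS)
Conditions: AcOH/THF/H2O (3:1:1), 25 °C
Reagents that add atoms: water, O
Why: Acid hydrolysis: the enol ether should be protonated at C7 from the convex face (the concave face is shielded by ring A and Me-17), which places H-7 cis to H-16 and the acetyl group cis to the C16–C15 bond, and the same conditions cleave the triethylsilyl ether while the tert-butyldimethylsilyl ether survives.

Step 20
Reactants: 27 methyl ketone diol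
Product: 28 3,14-diacetate
Conditions: Ac2O, DMAP, pyridine, 25 °C
Reagents that add atoms: acetic anhydride, CC(=O)OC(C)=O
Why: Acylation of both free secondary hydroxy groups with nucleophilic catalysis; O-2 stays silylated and the ketone is untouched.

Step 21
Reactants: 28 3,14-diacetate
Product: 29 enol triflate (C8(OTf)=C19H2)
Conditions: KN(SiMe3)2, THF, −78 °C; then PhNTf2, −78 °C
Reagents that add atoms: N-phenylbis(trifluoromethanesulfonimide), O=S(=O)(N(c1ccccc1)S(=O)(=O)C(F)(F)F)C(F)(F)F
Why: Kinetic deprotonation of the methyl ketone at its methyl group by the hindered amide base, followed by O-sulfonylation, should give the 1,1-disubstituted enol triflate without touching H-7 or the less acidic acetates; C19 is thereby in place as the exocyclic methylene.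

Step 22
Reactants: 29 enol triflate
Product: 30 (E)-alkenyl pinacol boronate
Conditions: second-generation Hoveyda–Grubbs catalyst (5 mol %), vinylboronic acid pinacol ester, CH2Cl2, 40 °C
Reagents that add atoms: vinylboronic acid pinacol ester, C=CB1OC(C)(C)C(C)(C)O1
Why: Olefin cross-metathesis of the monosubstituted alkene with the vinylboronate brings in C9, is E-selective for steric reasons and leaves the tetrasubstituted alkene and the electron-poor enol triflate untouched.

Step 23
Reactants: 30 (E)-alkenyl pinacol boronate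
Product: 31 2-O-TBS ether of the target
Conditions: Pd(PPh3)4 (20 mol %), TlOEt, THF/H2O (3:1), 0.001 M, slow addition, 25 °C
Reagents that add atoms: none
Why: Intramolecular Suzuki–Miyaura coupling at high dilution forms the C8–C9 bond and closes ring C; both alkene geometries are fixed before ring closure, and oxidative addition to the enol triflate should be faster than ionisation of the hindered allylic acetate.

Step 24
Reactants: 31 2-O-TBS ether of the target
Product: 32 target (2R,3R,4S,7R,12S,14S,16S)-3,14-diacetoxytrinervita-1(15),8(19),9E-trien-2-ol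
Conditions: HF·pyridine, pyridine, THF, 0 to 25 °C
Reagents that add atoms: none
Why: Fluoride-mediated silyl ether cleavage under non-basic conditions, which avoids migration of the neighbouring acetate.

Compound list
1 | ethyl 4-methylpent-4-enoate | C=C(C)CCC(=O)OCC | starting material
2 | N-methoxy-N,4-dimethylpent-4-enamide (Weinreb amide) | C=C(C)CCC(=O)N(C)OC | intermediate
3 | 7-methyloct-7-en-2-yn-4-one | CC#CC(=O)CCC(C)=C | intermediate
4 | (S)-7-methyloct-7-en-2-yn-4-ol | CC#C[C@@H](O)CCC(C)=C | intermediate
5 | (S)-4-[(4-methoxybenzyl)oxy]-7-methyloct-7-en-2-yne | CC#C[C@@H](OCc1ccc(OC)cc1)CCC(C)=C | intermediate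
6 | 4-[(4-methoxybenzyl)oxy]-3,6a-dimethyl-4,5,6,6a-tetrahydropentalen-2(1H)-one; C2 ketone, C15=C16, 7-ether cis to Me-18 (both up) | O=C1C(C)=C2[C@@H](OCc3ccc(OC)cc3)CC[C@]2(C)C1 | intermediate
7 | cis-fused 4-[(4-methoxybenzyl)oxy]-3,6a-dimethylhexahydropentalen-2(1H)-one; H-16, Me-18 and the 7-ether up; mixture of C15 epimers | O=C1C(C)[C@@H]2[C@@H](OCc3ccc(OC)cc3)CC[C@]2(C)C1 | intermediate
8 | 1-hydroxy derivative of 7 (hydroxy group on C3, up, cis to Me-18); C15 epimers | O=C1C(C)[C@@H]2[C@@H](OCc3ccc(OC)cc3)CC[C@]2(C)[C@H]1O | intermediate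
9 | 4-[(4-methoxybenzyl)oxy]-3,6a-dimethyl-1,2-bis(trimethylsilyloxy)-1,3a,4,5,6,6a-hexahydropentalene (C2=C15 silyl enol ether, 3-OSiMe3 up) | C[Si](C)(C)OC1=C(C)[C@@H]2[C@@H](OCc3ccc(OC)cc3)CC[C@]2(C)[C@H]1O[Si](C)(C)C | intermediate
10 | dibromocyclopropane adduct of 9 (CBr2 bridging C2 and C15 on the up face) | C[Si](C)(C)O[C@]12C(Br)(Br)[C@@]1(C)[C@@H]3[C@@H](OCc4ccc(OC)cc4)CC[C@]3(C)[C@H]2O[Si](C)(C)C | intermediate
11 | 3-O-trimethylsilyl ether of 12 | BrC1=C(C)[C@@H]2[C@@H](OCc3ccc(OC)cc3)CC[C@]2(C)[C@@H](O[Si](C)(C)C)C1=O | intermediate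
12 | 6-bromo-4-hydroxy-1-[(4-methoxybenzyl)oxy]-3a,7-dimethyl-1,2,3,3a,4,7a-hexahydro-5H-inden-5-one (C1 bromide, C2 ketone, C1=C15; 3-OH, Me-18, H-16 and 7-ether all up) | BrC1=C(C)[C@@H]2[C@@H](OCc3ccc(OC)cc3)CC[C@]2(C)[C@@H](O)C1=O | intermediate
13 | 6-bromo-1-[(4-methoxybenzyl)oxy]-3a,7-dimethyl-2,3,3a,4,5,7a-hexahydro-1H-indene-4,5-diol (3-OH up, 2-OH down, trans) | BrC1=C(C)[C@@H]2[C@@H](OCc3ccc(OC)cc3)CC[C@]2(C)[C@@H](O)[C@@H]1O | intermediate
14 | 2-O-tert-butyldimethylsilyl ether of 13 | BrC1=C(C)[C@@H]2[C@@H](OCc3ccc(OC)cc3)CC[C@]2(C)[C@@H](O)[C@@H]1O[Si](C)(C)C(C)(C)C | intermediate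
15 | 2-O-tert-butyldimethylsilyl 3-O-triethylsilyl ether of 13 | BrC1=C(C)[C@@H]2[C@@H](OCc3ccc(OC)cc3)CC[C@]2(C)[C@@H](O[Si](CC)(CC)CC)[C@@H]1O[Si](C)(C)C(C)(C)C | intermediate
16 | C7 alcohol: 15 without the 4-methoxybenzyl group (7-OH up) | BrC1=C(C)[C@@H]2[C@@H](O)CC[C@]2(C)[C@@H](O[Si](CC)(CC)CC)[C@@H]1O[Si](C)(C)C(C)(C)C | intermediate
17 | C7 ketone: 6-bromo-5-(tert-butyldimethylsilyloxy)-3a,7-dimethyl-4-(triethylsilyloxy)-2,3,3a,4,5,7a-hexahydro-1H-inden-1-one | BrC1=C(C)[C@@H]2C(=O)CC[C@]2(C)[C@@H](O[Si](CC)(CC)CC)[C@@H]1O[Si](C)(C)C(C)(C)C | intermediate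
18 | 1-(1-methoxyethylidene) derivative of 17 (C7=C8(OMe)CH3, E/Z mixture) | BrC1=C(C)[C@@H]2C(=C(C)OC)CC[C@]2(C)[C@@H](O[Si](CC)(CC)CC)[C@@H]1O[Si](C)(C)C(C)(C)C | intermediate
19 | (S)-4-benzyloxazolidin-2-one | O=C1OC[C@H](Cc2ccccc2)N1 | starting material
20 | (E)-but-2-enoyl chloride | C/C=C/C(Cl)=O | starting material
21 | (S)-4-benzyl-3-[(E)-but-2-enoyl]oxazolidin-2-one | C/C=C/C(=O)N1[C@@H](Cc2ccccc2)COC1=O | intermediate
22 | (S)-4-benzyl-3-[(S)-3-methylhex-5-enoyl]oxazolidin-2-one | C=CC[C@H](C)CC(=O)N1[C@@H](Cc2ccccc2)COC1=O | intermediate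
23 | (S)-N-methoxy-N,3-dimethylhex-5-enamide | C=CC[C@H](C)CC(=O)N(C)OC | intermediate
24 | C1 vinyllithium: 18 with lithium in place of bromine | [Li]C1=C(C)[C@@H]2C(=C(C)OC)CC[C@]2(C)[C@@H](O[Si](CC)(CC)CC)[C@@H]1O[Si](C)(C)C(C)(C)C | intermediate
25 | C14 enone: 18 with the (S)-3-methylhex-5-enoyl group on C1 in place of bromine | C=CC[C@H](C)CC(=O)C1=C(C)[C@@H]2C(=C(C)OC)CC[C@]2(C)[C@@H](O[Si](CC)(CC)CC)[C@@H]1O[Si](C)(C)C(C)(C)C | intermediate
26 | (14S)-allylic alcohol of 25 | C=CC[C@H](C)C[C@H](O)C1=C(C)[C@@H]2C(=C(C)OC)CC[C@]2(C)[C@@H](O[Si](CC)(CC)CC)[C@@H]1O[Si](C)(C)C(C)(C)C | intermediate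
27 | methyl ketone diol: 7-acetyl (down, H-7 up), 3-OH and 14-OH free, 2-OTBS, (12S,14S) side chain with terminal alkene | C=CC[C@H](C)C[C@H](O)C1=C(C)[C@@H]2[C@H](C(C)=O)CC[C@]2(C)[C@@H](O)[C@@H]1O[Si](C)(C)C(C)(C)C | intermediate
28 | 3,14-diacetate of 27 | C=CC[C@H](C)C[C@H](OC(C)=O)C1=C(C)[C@@H]2[C@H](C(C)=O)CC[C@]2(C)[C@@H](OC(C)=O)[C@@H]1O[Si](C)(C)C(C)(C)C | intermediate
29 | enol triflate of 28 (C8(OSO2CF3)=C19H2) | C=CC[C@H](C)C[C@H](OC(C)=O)C1=C(C)[C@@H]2[C@H](C(=C)OS(=O)(=O)C(F)(F)F)CC[C@]2(C)[C@@H](OC(C)=O)[C@@H]1O[Si](C)(C)C(C)(C)C | intermediate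
30 | (E)-alkenyl pinacol boronate of 29 (boron on C9, C9=C10 E) | CC1(C)OB(/C=C/C[C@H](C)C[C@H](OC(C)=O)C2=C(C)[C@@H]3[C@H](C(=C)OS(=O)(=O)C(F)(F)F)CC[C@]3(C)[C@@H](OC(C)=O)[C@@H]2O[Si](C)(C)C(C)(C)C)OC1(C)C | intermediate
31 | 2-O-tert-butyldimethylsilyl ether of the target (rings A, B and C complete) | C=C1/C=C/C[C@H](C)C[C@H](OC(C)=O)C2=C(C)[C@@H]3[C@H]1CC[C@]3(C)[C@@H](OC(C)=O)[C@@H]2O[Si](C)(C)C(C)(C)C | intermediate
32 | (2R,3R,4S,7R,12S,14S,16S)-3,14-diacetoxytrinervita-1(15),8(19),9E-trien-2-ol (CNP0323842.1) | C=C1/C=C/C[C@H](C)C[C@H](OC(C)=O)C2=C(C)[C@@H]3[C@H]1CC[C@]3(C)[C@@H](OC(C)=O)[C@@H]2O | target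

Total step count: 24. Longest linear sequence: 21 steps (steps 1–13 and 17–24); the three-step preparation of 23 (steps 14–16) runs in parallel.

Steps most likely to fail

Step 8. The tert-butoxide may desilylate the hindered tetrasubstituted enol ether before the carbene adds, or the cyclopropane may open only partly and give mixtures. The fallback keeps the one-carbon enlargement but separates it from the halogenation. It sets out from 9: Simmons–Smith cyclopropanation (Et2Zn, CH2I2, CH2Cl2, 0 °C) should give the siloxycyclopropane F1. Saegusa–Ito ring enlargement with FeCl3 in DMF cleaves the C2–C15 bond oxidatively and should give the β-chloro ketone F2, with loss of both silyl groups. NaOAc in methanol eliminates hydrogen chloride to give the ring-enlarged enone F3. Addition of bromine (pyridinium tribromide, CH2Cl2, 0 °C) and elimination with Et3N bring the route back to 12.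

Step 19. Protonation of the enol ether may occur partly from the concave face, or the acetyl-bearing C7 may lose its configuration by acid-catalysed enolisation. The fallback sets H-7 by hydroboration instead and never protonates C7 afterwards. It sets out from 17:
- Wittig ethylidenation (Ph3P=CHCH3, THF, −78 to 0 °C) should give the ethylidene compound F4.
- Hydroboration with BH3·THF from the convex face, then oxidation with NaBO3, should give the secondary alcohol F5 with H-7 up.
- Dess–Martin oxidation gives the methyl ketone F6.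
- Kinetic silylation (KN(SiMe3)2, TBSCl, THF, −78 °C) gives the terminal silyl enol ether F7, a masked methyl ketone whose hydrolysis protonates C19 and not C7.
- Bromine–lithium exchange and acylation with 23 under the conditions of step 17 give the enone F8, and reduction under the conditions of step 18 gives the alcohol F9.
- The conditions of step 19 then cleave the silyl enol ether and the triethylsilyl ether and bring the route back to 27.

Step 23. Intermolecular coupling to oligomers or protodeboronation may outpace closure of the strained eleven-membered ring. The fallback closes the ring at C9=C10 by metathesis instead of at C8–C9 by cross-coupling. It sets out from 29: Stille coupling with tributyl(vinyl)stannane (Pd(PPh3)4, LiCl, THF, 60 °C) should give the 2-substituted butadiene F10. Ring-closing metathesis between its diene terminus and the side-chain vinyl group (second-generation Hoveyda–Grubbs catalyst, toluene, 0.001 M, 80 °C) brings the route back to 31.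

Further compounds
F1 | step 8 | siloxycyclopropane from 9 (CH2 bridging C2 and C15 on the up face) | C[Si](C)(C)O[C@]12C[C@@]1(C)[C@@H]3[C@@H](OCc4ccc(OC)cc4)CC[C@]3(C)[C@H]2O[Si](C)(C)C
F2 | step 8 | β-chloro ketone: 7-chloro-4-hydroxy-1-[(4-methoxybenzyl)oxy]-3a,7-dimethyloctahydro-5H-inden-5-one (C15 epimers) | O=C1CC(C)(Cl)[C@@H]2[C@@H](OCc3ccc(OC)cc3)CC[C@]2(C)[C@H]1O
F3 | step 8 | ring-enlarged enone: 12 with hydrogen in place of bromine | O=C1C=C(C)[C@@H]2[C@@H](OCc3ccc(OC)cc3)CC[C@]2(C)[C@H]1O
F4 | step 19 | 1-ethylidene derivative of 17 (C7=C8H–CH3, E/Z mixture) | BrC1=C(C)[C@@H]2C(=CC)CC[C@]2(C)[C@@H](O[Si](CC)(CC)CC)[C@@H]1O[Si](C)(C)C(C)(C)C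
F5 | step 19 | secondary alcohol: C7 carries 1-hydroxyethyl (down), H-7 up; carbinol epimers | BrC1=C(C)[C@@H]2[C@H](C(C)O)CC[C@]2(C)[C@@H](O[Si](CC)(CC)CC)[C@@H]1O[Si](C)(C)C(C)(C)C
F6 | step 19 | methyl ketone: C7 carries acetyl (down), H-7 up | BrC1=C(C)[C@@H]2[C@H](C(C)=O)CC[C@]2(C)[C@@H](O[Si](CC)(CC)CC)[C@@H]1O[Si](C)(C)C(C)(C)C
F7 | step 19 | terminal tert-butyldimethylsilyl enol ether of F6 (C8(OTBS)=C19H2) | BrC1=C(C)[C@@H]2[C@H](C(=C)O[Si](C)(C)C(C)(C)C)CC[C@]2(C)[C@@H](O[Si](CC)(CC)CC)[C@@H]1O[Si](C)(C)C(C)(C)C
F8 | step 19 | C14 enone: F7 with the (S)-3-methylhex-5-enoyl group on C1 in place of bromine | C=CC[C@H](C)CC(=O)C1=C(C)[C@@H]2[C@H](C(=C)O[Si](C)(C)C(C)(C)C)CC[C@]2(C)[C@@H](O[Si](CC)(CC)CC)[C@@H]1O[Si](C)(C)C(C)(C)C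
F9 | step 19 | (14S)-allylic alcohol of F8 | C=CC[C@H](C)C[C@H](O)C1=C(C)[C@@H]2[C@H](C(=C)O[Si](C)(C)C(C)(C)C)CC[C@]2(C)[C@@H](O[Si](CC)(CC)CC)[C@@H]1O[Si](C)(C)C(C)(C)C
F10 | step 23 | 2-substituted butadiene: 29 with vinyl in place of the triflate group (C19H2=C8–C9H=CH2) | C=CC[C@H](C)C[C@H](OC(C)=O)C1=C(C)[C@@H]2[C@H](C(=C)C=C)CC[C@]2(C)[C@@H](OC(C)=O)[C@@H]1O[Si](C)(C)C(C)(C)C
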